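Treat the theta run as the alpha run with a head start, and reckon the head start.

| setting | alpha | beta | eta | theta |
|---|---|---|---|---|
| substrate | 300 mM | 180 mM | 300 mM | 600 mM |
| coupling partner | 300 mM | 180 mM | 300 mM | 600 mM |
| free catalyst | 3.00 mM | 3.00 mM | 3.00 mM | 3.00 mM |
| product |  |  | 90.0 mM |  |
| time |  |  |  | 24 min |

| run | time / min | [product] / mM |
|---|---|---|
| alpha run | 0.96 | 15.8 |
| alpha run | 1.6 | 27.2 |
| alpha run | 2.8 | 45.7 |
| alpha run | 4.8 | 75.7 |
| alpha run | 8.2 | 121.6 |
| alpha run | 14 | 179.4 |
| alpha run | 24 | 238.3 |
| beta run | 0.96 | 11.4 |
| beta run | 1.6 | 18.7 |
| beta run | 2.8 | 32.6 |
| beta run | 4.8 | 50.2 |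
| beta run | 8.2 | 78.2 |
| beta run | 14 | 111.9 |
| beta run | 24 | 140.3 |
| eta run | 0.96 | 106.1 |
| eta run | 1.6 | 117.0 |
| eta run | 2.8 | 135.6 |
| eta run | 4.8 | 166.8 |
| eta run | 8.2 | 211.3 |
| eta run | 14 | 270.0 |
| eta run | 24 | 327.9 |

(scatter of a reading: 0.9 mM)

- Overall: substrate + coupling partner -> product, with free catalyst as catalyst.
- Constant volume, constant temperature.
- The analysis sees a species whether free or bound.
- "The second partner" is coupling partner.

1. the beta run starts with 120 mM less of substrate and of coupling partner than the alpha run, and with no product. Compared where both hold the same amount of substrate, once fifteen percent of what the beta run was charged with has turned into product, is the beta run faster, slower or alike (within a tenth)?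
2. product in the theta run at 24 min, as a share of the substrate charged
3. which of these the readings show (the by-product binds the second partner / the loaded catalyst dies / the substrate ties up the catalyst / nothing beyond the main steps)

Test the head start first. The eta run, charged with 90.0 mM of product, makes 238 mM of new product by 24 min, against 238.3 mM in the alpha run, so added product shows no effect. The alpha run has made 120 mM after about 8.08 min, and then it holds the charge of the beta run. From there to 14 min it makes 59.4 mM, and the beta run, interpolated over the same span, makes 59.4 mM. So the two runs lie on one curve, and at equal substrate they look alike. Charges are equal, so c(substrate) equals c(coupling partner) throughout.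

Now price the curve. Call the reciprocal of the rate the cost of a millimolar of product. Over the first 2.8 min, a mean c(substrate) of 277 mM in the alpha run gives a rate of 16.3 mM/min, and 164 mM in the beta run gives a slower 11.6 mM/min. Split the cost into a part that falls with substrate and a flat part, the reciprocal of a ceiling rate:

cost = tau / c(substrate) + flat

tau = 9.85 min, ceiling rate = 38.8 mM/min

Set the two parts equal:

crossing = tau × ceiling rate = 382 mM

The crossing is the c(substrate) at which the two parts are equal.

Above it, the flat part weighs more. The theta run starts above this first crossing. Summing the cost from 600 mM down to 300 mM gives the head start: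

lead = tau ln(600/300) + (600 − 300) / ceiling rate = 14.5 min

The remaining 9.45 min run along the alpha curve, where a chord between readings gives 134 mM. Adding the 300 mM already made gives a share of 72.3%.

The lead is the weak link, since no run reaches above 300 mM. Reforge it from the rates over 4.8 min: tau becomes 12.2 min, the ceiling rate becomes 59.2 mM/min, the crossing becomes 722 mM, the lead becomes 13.5 min, and the share becomes 74.1%. The crossing is poorly read, but the share holds up better. Commit to 72.3% to 74.1%.

The forecast, reckoned separately, says alike, 72% (range 66% to 77%) and the substrate ties up the catalyst, on the grounds of an upward-curving plot “which points to substrate tying up catalyst”.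

The flask gives alike, 72.0% and the substrate ties up the catalyst.

    free catalyst + substrate ⇌ catalyst-substrate complex, settled at all times (16.90 /M)
    catalyst-substrate complex + coupling partner → product + free catalyst + by-product (47.82 /M/min)
    catalyst-substrate complex + substrate ⇌ doubly bound catalyst, settled at all times (4.480 /M)

Binding of substrate to the catalyst-substrate complex, which forms doubly bound catalyst (substrate inhibition), is the main reason the theta run holds 72.0% at 24 min. The theta charge stands at 1.57 times the first crossing, where the flat part of the cost is the heavier. Strike the flat part, and the cost tau / c(substrate), with tau as crossing over ceiling rate, gives a share of 91.3% at 24 min. The theta run without that binding reaches 91.1%.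

(The earlier runs and the new flask stem from a simulated flask for an exercise; the scatter is artificial.)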